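No reading so far shows starting material standing still: both earlier runs are still falling at their last point. So two chemists can argue over whether it ever stops, which is kinetic against thermodynamic control.

| setting | Wednesday's | Thursday's | eta | delta | beta |
|---|---|---|---|---|---|
| starting material | 0.036 M | 0.14 M | 0.072 M | 0.072 M | 0.072 M |
| temperature | 45 °C | 65 °C | 50 °C | 65 °C | 80 °C |
| remark | run made earlier | run made earlier |  |  |  |
| time |  |  | 40 min | 40 min | 40 min |

- Wednesday's (time / min: starting material / %, target / %): 10.0: 95.6, 4.3; 20.0: 90.4, 6.7; 30.0: 88.2, 8.5; 40.0: 84.6, 14.0; 50.0: 81.6, 15.3
- Thursday's (time / min: starting material / %, target / %): 2.00: 84.1, 12.6; 6.00: 66.1, 33.2; 10.0: 52.6, 46.2; 15.0: 42.3, 56.4; 25.0: 33.3, 65.6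

(scatter of a reading: 1 percentage point)

- percent here means starting material units held: one target or crystals or over-reaction product counts as two
- percent here means starting material units held: one idle adduct counts as three
- what is said of target includes crystals and idle adduct
- crystals is a solid; its amount is given per volume of the solution
- the numbers in the tables scatter by 1 percentage point (one standard deviation)
- candidate steps: target -> over-reaction product; crystals <-> target; starting material + target <-> idle adduct; 2 starting material <-> target
- in an amount of target, one idle adduct counts as one target

* which of these there is most of at the end, counted by the starting material in it, eta (starting material / target)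
* which of these there is most of at the end, counted by the starting material in it, delta (starting material / target)
* which of these there is most of at the end, counted by the starting material in it, beta (starting material / target)
* amount of the one of these that there is most of at the end, in percent of the starting material charged, eta
* amount of the one of these that there is most of at the end, in percent of the starting material charged, delta
* amount of the one of these that there is most of at the end, in percent of the starting material charged, beta

The first chemist holds that two starting material go to target with no way back. The inverse of the fraction left, less one, then grows in proportion to time. Thursday's reading at 10.0 min gives a rate constant, as a reading with its scatter, of 0.644 L mol⁻¹ min⁻¹ at 65 °C, which is also delta's temperature. For delta, 21.6 min is the charge time, the inverse of that constant times the charged [starting material]. On the plain curve the fraction left is the charge time over the charge time plus the elapsed time. That is my own reckoning, and it leaves 35.0% in delta, so about 65.0% as target.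

The second chemist points to Thursday's last reading, 33.3%. The plain curve gives 30.7% there, so the reading stands 2.6 percentage points above it, against a scatter of 1 point. She expects target to be held back.

The forecast takes her side: “Thursday's late slowing hints at reversibility”. It says starting material at 64% for eta, target at 60% for delta, where my plain curve gave 65.0%, and target at 72% for beta.

The flask gives starting material at 66.3% for eta, target at 58.1% for delta and target at 71.4% for beta. The forecast stands on each.

    target → over-reaction product (k = 3.52 × 10⁻⁵ min⁻¹, Ea = 117 kJ mol⁻¹)
    crystals ⇌ target, rate k2*(cs2 - [target]) while solid is left; crystals form when [target] > cs2 (solubility = 3.50 mM, k = 3.52 min⁻¹)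
    starting material + target ⇌ idle adduct, settled at all times (K = 8.42 L mol⁻¹, ΔH = −16.0 kJ mol⁻¹)
    2 starting material ⇌ target (K = 12.0 L mol⁻¹, k = 0.0925 L mol⁻¹ min⁻¹, Ea = 75.0 kJ mol⁻¹, ΔH = −5.00 kJ mol⁻¹)
    (constants at 50 °C)

Delta has not come to rest at 40 min, when its starting material stands at 41%: at 400 min, ten times as long, its starting material stands at 24.7% and its target at 73.8%. The charge time puts the plain curve at 5.12% by then, so delta stands above it, at 17.8 mM of [starting material]. Eta and beta reach 26.3% and 25.7% at that time. As far as these two flasks show, the plain view has its region where its remainder stands well above that level: for eta the forecast's simple decay gave 64%, which is 46.1 mM, and the flask stands 2.3 points above it; for delta the plain 35.0% is 25.2 mM, and the flask stands 6.0 points above it.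

For the neighbour of delta with 0.29 M charged, all else held, the charge time is 5.36 min. The plain curve leaves 11.8%, which is 34.2 mM, twice that level, so the plain view should hold there; that flask gives 13.3%.

All runs are simulated from invented constants; noise was put on by code.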